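**Plan**

1. Retrosynthesis: first the eight O-benzyl groups are cut, then the C2–C1' bond between ring C of the flavanone and its ring B, then the biaryl bond C5'–C6'' between ring B and the benzo ring (ring D) of the flavone, and last the C6''–I bond, which leads back to luteolin.
2. Forward, aryl half: luteolin is benzylated, iodinated at C6'' under control of the free 5''-OH, benzylated again and joined by Suzuki–Miyaura coupling to a 2,3-bis(benzyloxy)-5-chlorophenylboronate; the remaining chloride is then turned into a boronic acid at C1'.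
3. Forward, union: rings A and C are made in one step as 5,7-bis(benzyloxy)chromone, the arylboronic acid is added to its C2, and hydrogenolysis of all benzyl ethers ends the route.
4. Enabling feature: C2 of ring C is β to the C4 ketone and bound to O1, so at the chromone level C2=C3–C4=O is an enone with C2 as its β-carbon. C1' of ring B has hydrogen at both ortho positions (C2', C6'). The other enone of the molecule, the flavone C2''=C3'', is β,β-disubstituted and stays out of the reaction.
5. Stereochemistry: the only stereocentre, C2 (S), is set in the joining step by a chiral bisphosphine on monovalent rhodium and is kept by a neutral end game.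

Key step: step 11

Assumption: the (S)-configured biaryl bisphosphine is taken to show the same sense of induction on a chromone as on 2-cyclohexenone, which gives the (2S)-flavanone; if the sense were opposite, the (R)-ligand would be used in step 11 with no other change.

**Route**

Step 1
Reactants: 1 luteolin
Product: 2 7-(benzyloxy)-2-[3,4-bis(benzyloxy)phenyl]-5-hydroxy-4H-chromen-4-one
Conditions: BnBr (3.2 equiv), K2CO3, DMF, rt
Reagents that add atoms: benzyl bromide, BrCc1ccccc1
Why: Williamson etherification; the 5-OH is held in a hydrogen bond to the C4 carbonyl and is the least reactive phenol, so three equivalents of benzyl bromide at room temperature should leave it free.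

Step 2
Reactants: 2 7-(benzyloxy)-2-[3,4-bis(benzyloxy)phenyl]-5-hydroxy-4H-chromen-4-one
Product: 3 7-(benzyloxy)-2-[3,4-bis(benzyloxy)phenyl]-5-hydroxy-6-iodo-4H-chromen-4-one
Conditions: BnMe3N+ ICl2− (1.05 equiv), CaCO3, CH2Cl2/MeOH, rt
Reagents that add atoms: benzyltrimethylammonium dichloroiodate, C[N+](C)(C)Cc1ccccc1.Cl[I-]Cl
Why: Electrophilic aromatic iodination directed by the free phenol; with a free chelated 5-OH and a 7-alkoxy group this buffered reagent is known to iodinate 5,7-dioxygenated flavones at C6 (ortho to the phenol) and not at C8, and the catechol diether ring, which has no free OH and is deactivated by the chromone, should not react.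

Step 3
Reactants: 3 7-(benzyloxy)-2-[3,4-bis(benzyloxy)phenyl]-5-hydroxy-6-iodo-4H-chromen-4-one
Product: 4 5,7-bis(benzyloxy)-2-[3,4-bis(benzyloxy)phenyl]-6-iodo-4H-chromen-4-one
Conditions: BnBr, Cs2CO3, DMF, 60 °C
Reagents that add atoms: benzyl bromide, BrCc1ccccc1
Why: Williamson etherification of the chelated and hindered 5-OH, which needs the stronger base and heat; it has to follow the iodination because a 5-alkoxy group would steer the iodine to C8.

Step 4
Reactants: 5 3-bromo-5-chloro-2-hydroxybenzaldehyde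
Product: 7 3-bromo-5-chlorobenzene-1,2-diol, via aryl formate 6 (not isolated)
Conditions: 30% H2O2, aq NaOH, 0 °C to rt; then HCl work-up
Reagents that add atoms: hydrogen peroxide, OO
Why: Dakin oxidation; hydroperoxide adds to the aldehyde, the aryl group migrates to oxygen (favoured by the ortho-hydroxyl) and the formate ester is hydrolysed in the basic medium.

Step 5
Reactants: 7 3-bromo-5-chlorobenzene-1,2-diol
Product: 8 1,2-bis(benzyloxy)-3-bromo-5-chlorobenzene
Conditions: BnBr (2.4 equiv), K2CO3, DMF, 60 °C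
Reagents that add atoms: benzyl bromide, BrCc1ccccc1
Why: Twofold Williamson etherification of a catechol, which also removes its sensitivity to oxidation.

Step 6
Reactants: 8 1,2-bis(benzyloxy)-3-bromo-5-chlorobenzene
Product: 9 2-[2,3-bis(benzyloxy)-5-chlorophenyl]-4,4,5,5-tetramethyl-1,3,2-dioxaborolane
Conditions: B2pin2, PdCl2(dppf) (5 mol %), KOAc, 1,4-dioxane, 85 °C
Reagents that add atoms: bis(pinacolato)diboron, CC1(C)OB(OC1(C)C)B1OC(C)(C)C(C)(C)O1
Why: Miyaura borylation; zerovalent palladium with the arylphosphine dppf inserts into the C–Br bond but not into the unactivated C–Cl bond, and KOAc is too weak a base to start a Suzuki coupling of the product.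

Step 7
Reactants: 4 5,7-bis(benzyloxy)-2-[3,4-bis(benzyloxy)phenyl]-6-iodo-4H-chromen-4-one; 9 2-[2,3-bis(benzyloxy)-5-chlorophenyl]-4,4,5,5-tetramethyl-1,3,2-dioxaborolane (1.5 equiv)
Product: 10 5,7-bis(benzyloxy)-6-[2,3-bis(benzyloxy)-5-chlorophenyl]-2-[3,4-bis(benzyloxy)phenyl]-4H-chromen-4-one
Conditions: Pd(PPh3)4 (10 mol %), K3PO4, DMF/H2O, 90 °C
Reagents that add atoms: none
Why: Suzuki–Miyaura coupling to a biaryl with three ortho substituents, the coupling type used for 6-iodo-5,7-dialkoxyflavones with ortho-alkoxyarylboronates; Pd(PPh3)4 inserts only into the C–I bond, so the chloride at the future C1' should survive.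

Step 8
Reactants: 10 5,7-bis(benzyloxy)-6-[2,3-bis(benzyloxy)-5-chlorophenyl]-2-[3,4-bis(benzyloxy)phenyl]-4H-chromen-4-one
Product: 11 5,7-bis(benzyloxy)-6-[2,3-bis(benzyloxy)-5-(4,4,5,5-tetramethyl-1,3,2-dioxaborolan-2-yl)phenyl]-2-[3,4-bis(benzyloxy)phenyl]-4H-chromen-4-one
Conditions: B2pin2, Pd2(dba)3 (2.5 mol %), XPhos (10 mol %), KOAc, 1,4-dioxane, 100 °C
Reagents that add atoms: bis(pinacolato)diboron, CC1(C)OB(OC1(C)C)B1OC(C)(C)C(C)(C)O1
Why: Miyaura borylation of an aryl chloride, for which the bulky electron-rich biarylphosphine is needed; the chloride has hydrogen at both ortho positions and the flavone enone and benzyl ethers are inert to these conditions.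

Step 9
Reactants: 11 5,7-bis(benzyloxy)-6-[2,3-bis(benzyloxy)-5-(4,4,5,5-tetramethyl-1,3,2-dioxaborolan-2-yl)phenyl]-2-[3,4-bis(benzyloxy)phenyl]-4H-chromen-4-one
Product: 12 {3,4-bis(benzyloxy)-5-[5,7-bis(benzyloxy)-2-[3,4-bis(benzyloxy)phenyl]-4-oxo-4H-chromen-6-yl]phenyl}boronic acid
Conditions: NaIO4, NH4OAc, acetone/THF/H2O, rt
Reagents that add atoms: water, O
Why: Oxidative cleavage of the pinacol ester; periodate destroys the pinacol set free by reversible hydrolysis and so drives the ester to the free boronic acid, which transmetalates to rhodium much faster than the ester.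

Step 10
Reactants: 13 1-[2,4-bis(benzyloxy)-6-hydroxyphenyl]ethan-1-one
Product: 15 5,7-bis(benzyloxy)-4H-chromen-4-one, via enaminone 14 (not isolated)
Conditions: Me2NCH(OMe)2, toluene, 100 °C; evaporate; AcOH, 80 °C
Reagents that add atoms: N,N-dimethylformamide dimethyl acetal, COC(OC)N(C)C
Why: Condensation of the methyl ketone with the amide acetal gives the enaminone, and in acid the phenol adds to its β-carbon (6-endo addition–elimination) with loss of dimethylamine, the standard chromone synthesis from 2-hydroxyacetophenones.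

Step 11
Reactants: 12 {3,4-bis(benzyloxy)-5-[5,7-bis(benzyloxy)-2-[3,4-bis(benzyloxy)phenyl]-4-oxo-4H-chromen-6-yl]phenyl}boronic acid; 15 5,7-bis(benzyloxy)-4H-chromen-4-one (2 equiv)
Product: 16 (2S)-5,7-bis(benzyloxy)-2-{3,4-bis(benzyloxy)-5-[5,7-bis(benzyloxy)-2-[3,4-bis(benzyloxy)phenyl]-4-oxo-4H-chromen-6-yl]phenyl}-2,3-dihydro-4H-chromen-4-one
Conditions: [Rh(OH)(cod)]2 (3 mol %), (S)-2,2'-bis[bis(3,4,5-trifluorophenyl)phosphino]-6,6'-dimethoxy-1,1'-biphenyl (7 mol %), toluene/H2O (10:1), 30 °C
Reagents that add atoms: none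
Why: The boronic acid transmetalates to the Rh–OH complex of monovalent rhodium, the aryl–rhodium bond adds syn across C2=C3 of 15 with the aryl group going to C2, and water protonates the oxa-π-allyl rhodium enolate, which frees the ketone and returns Rh–OH. The closest known reaction type is the rhodium-catalysed asymmetric 1,4-addition of arylboronic acids to chromones (Hayashi–Miyaura reaction), an established route to 2-arylchroman-4-ones. No ring is closed: ring C is already present and only passes from the chromone to the chromanone level. The new stereocentre C2 is controlled by the (S)-configured biaryl bisphosphine, whose quadrant model places the aryl group on the face of C2 that gives the (2S) configuration. The step needs site selectivity between two enones and a carbometalation faster than protonolysis of the aryl–rhodium bond: the flavone C2''=C3'' bond of 12 has a fully substituted β-carbon and should not insert, C2 of 15 carries only hydrogen, C1' has hydrogen at both ortho positions, and 15 is used in excess. The electron-poor ligand allows a low temperature in a neutral medium without added base, so the rhodium enolate should be protonated before ring C can open to the 2'-hydroxychalcone, the pathway that would erode the configuration at C2.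

Step 12
Reactants: 16 (2S)-5,7-bis(benzyloxy)-2-{3,4-bis(benzyloxy)-5-[5,7-bis(benzyloxy)-2-[3,4-bis(benzyloxy)phenyl]-4-oxo-4H-chromen-6-yl]phenyl}-2,3-dihydro-4H-chromen-4-one
Product: 17 (2S)-2-{3,4-dihydroxy-5-[5,7-dihydroxy-2-(3,4-dihydroxyphenyl)-4-oxo-4H-chromen-6-yl]phenyl}-5,7-dihydroxy-2,3-dihydro-4H-chromen-4-one
Conditions: H2 (1 atm), Pd/C (palladium on carbon, 10 wt % Pd), THF/MeOH, rt
Reagents that add atoms: none
Why: Hydrogenolysis of aryl benzyl ethers, which should be much faster than reduction of the flavone C2''=C3'' bond or of the two ketones; the neutral medium avoids the base-induced ring opening that racemises flavanones with a free 4'-OH.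

**Compound list**

1 | luteolin, 2-(3,4-dihydroxyphenyl)-5,7-dihydroxy-4H-chromen-4-one | O=c1cc(-c2ccc(O)c(O)c2)oc2cc(O)cc(O)c12 | starting material
2 | 7-(benzyloxy)-2-[3,4-bis(benzyloxy)phenyl]-5-hydroxy-4H-chromen-4-one | O=c1cc(-c2ccc(OCc3ccccc3)c(OCc3ccccc3)c2)oc2cc(OCc3ccccc3)cc(O)c12 | intermediate
3 | 7-(benzyloxy)-2-[3,4-bis(benzyloxy)phenyl]-5-hydroxy-6-iodo-4H-chromen-4-one | O=c1cc(-c2ccc(OCc3ccccc3)c(OCc3ccccc3)c2)oc2cc(OCc3ccccc3)c(I)c(O)c12 | intermediate
4 | 5,7-bis(benzyloxy)-2-[3,4-bis(benzyloxy)phenyl]-6-iodo-4H-chromen-4-one | O=c1cc(-c2ccc(OCc3ccccc3)c(OCc3ccccc3)c2)oc2cc(OCc3ccccc3)c(I)c(OCc3ccccc3)c12 | intermediate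
5 | 3-bromo-5-chloro-2-hydroxybenzaldehyde | O=Cc1cc(Cl)cc(Br)c1O | starting material
6 | 3-bromo-5-chloro-2-hydroxyphenyl formate | O=COc1cc(Cl)cc(Br)c1O | intermediate
7 | 3-bromo-5-chlorobenzene-1,2-diol | Oc1cc(Cl)cc(Br)c1O | intermediate
8 | 1,2-bis(benzyloxy)-3-bromo-5-chlorobenzene | Clc1cc(Br)c(OCc2ccccc2)c(OCc2ccccc2)c1 | intermediate
9 | 2-[2,3-bis(benzyloxy)-5-chlorophenyl]-4,4,5,5-tetramethyl-1,3,2-dioxaborolane | Clc1cc(B2OC(C)(C)C(C)(C)O2)c(OCc2ccccc2)c(OCc2ccccc2)c1 | intermediate
10 | 5,7-bis(benzyloxy)-6-[2,3-bis(benzyloxy)-5-chlorophenyl]-2-[3,4-bis(benzyloxy)phenyl]-4H-chromen-4-one | O=c1cc(-c2ccc(OCc3ccccc3)c(OCc3ccccc3)c2)oc2cc(OCc3ccccc3)c(-c3cc(Cl)cc(OCc4ccccc4)c3OCc3ccccc3)c(OCc3ccccc3)c12 | intermediate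
11 | 5,7-bis(benzyloxy)-6-[2,3-bis(benzyloxy)-5-(4,4,5,5-tetramethyl-1,3,2-dioxaborolan-2-yl)phenyl]-2-[3,4-bis(benzyloxy)phenyl]-4H-chromen-4-one | O=c1cc(-c2ccc(OCc3ccccc3)c(OCc3ccccc3)c2)oc2cc(OCc3ccccc3)c(-c3cc(B4OC(C)(C)C(C)(C)O4)cc(OCc4ccccc4)c3OCc3ccccc3)c(OCc3ccccc3)c12 | intermediate
12 | {3,4-bis(benzyloxy)-5-[5,7-bis(benzyloxy)-2-[3,4-bis(benzyloxy)phenyl]-4-oxo-4H-chromen-6-yl]phenyl}boronic acid | O=c1cc(-c2ccc(OCc3ccccc3)c(OCc3ccccc3)c2)oc2cc(OCc3ccccc3)c(-c3cc(B(O)O)cc(OCc4ccccc4)c3OCc3ccccc3)c(OCc3ccccc3)c12 | intermediate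
13 | 1-[2,4-bis(benzyloxy)-6-hydroxyphenyl]ethan-1-one | CC(=O)c1c(O)cc(OCc2ccccc2)cc1OCc1ccccc1 | starting material
14 | (2E)-1-[2,4-bis(benzyloxy)-6-hydroxyphenyl]-3-(dimethylamino)prop-2-en-1-one | CN(C)/C=C/C(=O)c1c(O)cc(OCc2ccccc2)cc1OCc1ccccc1 | intermediate
15 | 5,7-bis(benzyloxy)-4H-chromen-4-one | O=c1ccoc2cc(OCc3ccccc3)cc(OCc3ccccc3)c12 | intermediate
16 | (2S)-5,7-bis(benzyloxy)-2-{3,4-bis(benzyloxy)-5-[5,7-bis(benzyloxy)-2-[3,4-bis(benzyloxy)phenyl]-4-oxo-4H-chromen-6-yl]phenyl}-2,3-dihydro-4H-chromen-4-one | O=C1C[C@@H](c2cc(OCc3ccccc3)c(OCc3ccccc3)c(-c3c(OCc4ccccc4)cc4oc(-c5ccc(OCc6ccccc6)c(OCc6ccccc6)c5)cc(=O)c4c3OCc3ccccc3)c2)Oc2cc(OCc3ccccc3)cc(OCc3ccccc3)c21 | intermediate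
17 | (2S)-2-{3,4-dihydroxy-5-[5,7-dihydroxy-2-(3,4-dihydroxyphenyl)-4-oxo-4H-chromen-6-yl]phenyl}-5,7-dihydroxy-2,3-dihydro-4H-chromen-4-one | O=C1C[C@@H](c2cc(O)c(O)c(-c3c(O)cc4oc(-c5ccc(O)c(O)c5)cc(=O)c4c3O)c2)Oc2cc(O)cc(O)c21 | target

**Count and risks**

Total step count: 12. Longest linear sequence: 8 steps (1, 2, 3, 7, 8, 9, 11, 12, from luteolin).

Steps most likely to fail:

Step 11. The aryl–rhodium species may be protonated (protodeboronation of 12) faster than it inserts into the electron-rich chromone, or the rhodium enolate may open ring C reversibly, so that conversion or enantiomeric purity is poor. The fallback gives up catalyst control of C2. It sets out from 12 and 15, which are joined by the achiral conjugate addition under cationic divalent palladium (Pd(OCOCF3)2, 2,2'-bipyridine, AcOH/THF/H2O, 60 °C), a carbopalladation that runs in acidic medium, to give the racemic octabenzyl ether F1. Its enantiomers are then separated by preparative chromatography on a polysaccharide chiral stationary phase (cellulose tris(3,5-dimethylphenylcarbamate)), and the (2S)-enantiomer is 16, where the route is rejoined.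

Step 7. Transmetalation at the arylpalladium iodide with two ortho benzyloxy groups may be slow, so that protodeboronation of 9 and hydrodeiodination of 4 take over. The fallback changes the nucleophile to an organozinc reagent, which transmetalates without base. It sets out from 8: bromine–lithium exchange (n-BuLi, THF, −78 °C, the chloride is not touched) gives [2,3-bis(benzyloxy)-5-chlorophenyl]lithium F2, ZnCl2 turns it into [2,3-bis(benzyloxy)-5-chlorophenyl]zinc chloride F3, and Negishi coupling with iodide 4 (Pd(PPh3)4, THF, 60 °C) gives 10, where the route is rejoined; step 6 and compound 9 are then not needed.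

Step 12. The long exposure needed to cleave eight ethers may lead to saturation of the flavone C2''=C3'' bond or hydrogenolysis of the benzylic C2–O1 bond of ring C, and partly debenzylated material may precipitate on the catalyst and stall the reaction. The fallback replaces reduction by Lewis-acid ether cleavage. It sets out from 16: BCl3 with pentamethylbenzene as a non-basic benzyl-cation scavenger (CH2Cl2, −78 °C) should give 17 directly, with no new intermediate; the low temperature is chosen to keep ring C closed and the scavenger to prevent C-benzylation of the phenol rings.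

**Further compounds**

F1 | step 11 | racemic 5,7-bis(benzyloxy)-2-{3,4-bis(benzyloxy)-5-[5,7-bis(benzyloxy)-2-[3,4-bis(benzyloxy)phenyl]-4-oxo-4H-chromen-6-yl]phenyl}-2,3-dihydro-4H-chromen-4-one | O=C1CC(c2cc(OCc3ccccc3)c(OCc3ccccc3)c(-c3c(OCc4ccccc4)cc4oc(-c5ccc(OCc6ccccc6)c(OCc6ccccc6)c5)cc(=O)c4c3OCc3ccccc3)c2)Oc2cc(OCc3ccccc3)cc(OCc3ccccc3)c21
F2 | step 7 | [2,3-bis(benzyloxy)-5-chlorophenyl]lithium | [Li]c1cc(Cl)cc(OCc2ccccc2)c1OCc1ccccc1
F3 | step 7 | [2,3-bis(benzyloxy)-5-chlorophenyl]zinc chloride | Cl[Zn]c1cc(Cl)cc(OCc2ccccc2)c1OCc1ccccc1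
F0 | step 12 | none | none
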